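Start from the time: the flask gets 5.0 h, so ask first whether its starting material clears well inside that.

common to all: gas 39 mM (held)
- Tuesday's: starting material 0.25 M; second substrate 2.5 M; third substrate 1 M; run made earlier
- Wednesday's: starting material 0.38 M; second substrate 2.5 M; third substrate 1 M; run made earlier
- flask: starting material 0.50 M; second substrate 2.50 M; third substrate 1.00 M; time 5.0 h

- Tuesday's (time / h: starting material / %, target / %, isomer of the product / %): 0.833: 40.3, 18.2, 41.2; 2.00: 1.9, 21.2, 76.1; 4.00: 0, 20.9, 79.0; 6.00: 0.2, 21.8, 78.8
- Wednesday's (time / h: starting material / %, target / %, isomer of the product / %): 0.500: 64.0, 13.9, 21.9; 1.00: 32.0, 19.3, 47.9; 2.50: 0, 20.9, 78.3; 6.00: 0.7, 19.9, 78.2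

(standard deviation of a reading: 0.5 percentage points)

- which holds at 5.0 h: what has brought the reaction to rest, or that it has not come to rest (forward and back rates have come level / all of the starting material has reacted / it is still moving)
- share of the starting material used up at 5.0 h
- target at 5.0 h, in percent of the starting material charged
- isomer of the product at 5.0 h, in percent of the starting material charged

- at the start none of the gas is in solution
- the reaction counts as stopped when no species that holds the starting material changes by six tenths of a point or more over the second half of the time

Read the early fall of starting material as a fraction of the charge per hour. Tuesday's run loses 0.717 h⁻¹ and Wednesday's 0.720 h⁻¹, so carry that level figure to the flask at 0.50 M. Invert it: 1.39 h is the clearing time, the time in which that straight fall empties the charge.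

Now count time in clearing times. The flask has 3.60. The weak link is the straight line, since Tuesday's run still holds 1.9% at 2.00 h, later than the clearing time, and Wednesday's run first reads 0% at 2.50 h. Reforge it: demand 1.80 clearing times for a clean end. The flask has more than that, so commit to 100% conversion.

Then read the split, target over target plus isomer. Wednesday's first reading gives 38.8%, while the last two readings of both runs pooled give 21.0%. This is the look of kinetic giving way to thermodynamic control. Commit the flask to target 21.0% and isomer 79.0%.

The forecast reads: all of the starting material has reacted, conversion 100%, target 20.9%, isomer 78.9%, holding that “the reaction stops because the starting material is exhausted”. Its target stands below mine.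

The flask gives: all of the starting material has reacted, conversion 100%, target 21.3%, isomer 78.7%.

    starting material + coupling partner → target (k = 2.72 M⁻¹ min⁻¹)
    second substrate + coupling partner → second product (k = 1.44 M⁻¹ min⁻¹)
    third substrate + coupling partner → third product (k = 3.29 M⁻¹ min⁻¹)
    gas ⇌ coupling partner, rate k4*(csat - [coupling partner]) (kL = 1.01 min⁻¹)
    2 third substrate → self-condensation product (k = 0.00876 M⁻¹ min⁻¹)
    target ⇌ isomer of the product (K = 3.69, k = 0.115 min⁻¹)

At 3.60 clearing times the flask holds 0% of its starting material. Stop the same flask at 80 min: that is 0.960 clearing times, fewer than the 1.80 demanded, so expect it still moving. The straight fall puts 4.00% of starting material there, but this neighbouring flask holds 18.5%, with target at 21.4% and isomer at 60.1%.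

(The data are simulated from invented constants; the scatter is artificial.)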